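**Retrosynthetic overview**

1. The route rests on ring B, the dihydropyran of the chroman (O1–C2–C3–C4–C4a–C8a), and its single stereocentre, the quaternary C2 (R, bearing CH3 and the side chain). C2, C3 and C4 map onto C3', C2' and C1' of a (2E,6E)-farnesyl chain, and O1 is the phenol oxygen ortho to that chain.
2. Last stage: the side-chain carboxyl comes from the terminal E-methyl of the isopropylidene end (SeO2 allylic oxidation, MnO2, NaClO2) on the phenol acetate of chroman 10.
3. Key disconnection: O1–C2 of ring B, leading back to open-chain 2-methyl-6-farnesylhydroquinone 9, closed by tocopherol cyclase. Ring A (benzene) is bought; ring B is the only ring formed.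
4. Hydroquinone 9 comes from quinone 8 and dimethyl ether 7; the aryl–C1' bond is made from the arylcopper of bromide 3 and (2E,6E)-farnesyl bromide 4. Bromide 3 is made from 4-methoxy-2-methylphenol 1 by ortho-bromination and O-methylation.

Key step: step 6

Assumption: recombinant tocopherol cyclase (produced in Escherichia coli from a purchased synthetic gene) is treated as an available catalyst, and its preparation is not counted as a step.

**Route**

Step 1
Reactants: 1 4-methoxy-2-methylphenol
Product: 2 2-bromo-4-methoxy-6-methylphenol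
Conditions: NBS (1.0 equiv), i-Pr2NH (cat.), CH2Cl2, 0 °C
Reagents that add atoms: N-bromosuccinimide, O=C1CCC(=O)N1Br
Why: Electrophilic aromatic bromination directed by the free hydroxyl should go to C6, the only open position ortho to OH, since the para position carries OMe (amine-catalysed ortho-bromination of phenols).

Step 2
Reactants: 2 2-bromo-4-methoxy-6-methylphenol
Product: 3 1-bromo-2,5-dimethoxy-3-methylbenzene
Conditions: MeI, K2CO3, acetone, reflux
Reagents that add atoms: iodomethane, CI
Why: Williamson O-methylation of the phenoxide gives the dimethyl ether, which is stable to organolithium reagents and can later be removed oxidatively without acid.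

Step 3
Reactants: 3 1-bromo-2,5-dimethoxy-3-methylbenzene; 4 (2E,6E)-farnesyl bromide
Product: 7 1-[(2E,6E)-3,7,11-trimethyldodeca-2,6,10-trien-1-yl]-2,5-dimethoxy-3-methylbenzene, via aryllithium 5 (not isolated), via arylcopper 6 (not isolated)
Conditions: n-BuLi, THF, −78 °C; CuBr·SMe2 (1.0 equiv), −78 to −30 °C; then 4, −78 to 0 °C
Reagents that add atoms: none
Why: Bromine–lithium exchange fixes the metal at the carbon ortho to the flanked methoxy group, and the derived arylcopper should displace the primary allylic bromide at C1 (SN2 allylation of an organocopper reagent) with retention of the 2E geometry.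

Step 4
Reactants: 7 1-[(2E,6E)-3,7,11-trimethyldodeca-2,6,10-trien-1-yl]-2,5-dimethoxy-3-methylbenzene
Product: 8 2-methyl-6-[(2E,6E)-3,7,11-trimethyldodeca-2,6,10-trien-1-yl]cyclohexa-2,5-diene-1,4-dione
Conditions: (NH4)2Ce(NO3)6 (2.5 equiv), MeCN/H2O, 0 °C, short reaction time
Reagents that add atoms: water, O
Why: Oxidative demethylation of a 1,4-dimethoxyarene by single-electron transfer to tetravalent cerium gives the para-quinone under conditions that leave isolated trisubstituted alkenes intact, as in the usual unmasking of polyprenylquinones.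

Step 5
Reactants: 8 2-methyl-6-[(2E,6E)-3,7,11-trimethyldodeca-2,6,10-trien-1-yl]cyclohexa-2,5-diene-1,4-dione
Product: 9 2-methyl-6-[(2E,6E)-3,7,11-trimethyldodeca-2,6,10-trien-1-yl]benzene-1,4-diol
Conditions: aq. Na2S2O4, Et2O, rt, Ar; used at once
Reagents that add atoms: none
Why: Dithionite reduction of a quinone to its hydroquinone is fast and neutral, so the acid-sensitive ortho-prenylphenol is delivered uncyclised.

Step 6
Reactants: 9 2-methyl-6-[(2E,6E)-3,7,11-trimethyldodeca-2,6,10-trien-1-yl]benzene-1,4-diol
Product: 10 (2R)-2-[(3E)-4,8-dimethylnona-3,7-dien-1-yl]-2,8-dimethylchroman-6-ol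
Conditions: recombinant tocopherol cyclase (variant picked from a panel to give the 2R chromanol), 9 added in EtOH, potassium phosphate buffer pH 7.3, sodium ascorbate, dithiothreitol, Ar, dark, 30 °C
Reagents that add atoms: none
Why: The cyclase binds the hydroquinone head and the first isoprene unit, an active-site acid protonates C2' of the proximal C2'=C3' alkene on one face, and the neighbouring C1 phenol oxygen adds to the tertiary cationic centre at C3' on the opposite face, so that O1–C2 forms by anti, Markovnikov-oriented addition. The closest known reactions are the enzyme's own conversions of 2-methyl-6-phytyl- and 2-methyl-6-geranylgeranylhydroquinone into δ-tocopherol and δ-tocotrienol, of which 9 is the C15 homologue. Ring B closes in the 6-endo-trig mode, the oxygen attacking the methyl-bearing alkene carbon, whereas the 5-exo alternative would be anti-Markovnikov. The C2 stereocentre is set by the enzyme alone, which fixes the face of protonation and of oxygen attack on the achiral substrate and is chosen to deliver the 2R configuration. The step needs site selectivity among three trisubstituted alkenes; the active site places its acid only at the alkene next to the ring, and at neutral pH no free acid is present to cause racemic closure or cation–olefin cyclisation of the distal alkenes, while the C4 hydroxyl is meta to the chain and cannot reach it. Ascorbate, dithiothreitol and argon keep 9 in the hydroquinone state, the only form the enzyme accepts.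

Step 7
Reactants: 10 (2R)-2-[(3E)-4,8-dimethylnona-3,7-dien-1-yl]-2,8-dimethylchroman-6-ol
Product: 11 (2R)-2-[(3E)-4,8-dimethylnona-3,7-dien-1-yl]-2,8-dimethylchroman-6-yl acetate
Conditions: Ac2O, pyridine, DMAP (cat.), CH2Cl2, 0 °C to rt
Reagents that add atoms: acetic anhydride, CC(=O)OC(C)=O
Why: Acylation of the phenol removes the easily oxidised chromanol function before the three oxidations that follow.

Step 8
Reactants: 11 (2R)-2-[(3E)-4,8-dimethylnona-3,7-dien-1-yl]-2,8-dimethylchroman-6-yl acetate
Product: 12 (2R)-2-[(3E,7E)-9-hydroxy-4,8-dimethylnona-3,7-dien-1-yl]-2,8-dimethylchroman-6-yl acetate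
Conditions: SeO2 (cat.), t-BuOOH, salicylic acid (cat.), CH2Cl2, 0 °C to rt
Reagents that add atoms: tert-butyl hydroperoxide, CC(C)(C)OO (terminal source of the new oxygen); selenium dioxide, O=[Se]=O (catalytic oxygen carrier)
Why: Riley-type allylic oxidation (ene reaction then [2,3]-sigmatropic shift) is known to attack the E-methyl of the terminal isopropylidene group of polyprenyl chains in preference to the internal alkene and gives the (E)-allylic alcohol; any enal 13 formed by over-oxidation converges in step 9.

Step 9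
Reactants: 12 (2R)-2-[(3E,7E)-9-hydroxy-4,8-dimethylnona-3,7-dien-1-yl]-2,8-dimethylchroman-6-yl acetate
Product: 13 (2E,6E)-9-[(2R)-6-acetoxy-2,8-dimethylchroman-2-yl]-2,6-dimethylnona-2,6-dienal
Conditions: activated MnO2, CH2Cl2, rt
Reagents that add atoms: none
Why: MnO2 oxidises allylic alcohols selectively to enals without touching the aryl acetate, the alkenes or the alkene geometry.

Step 10
Reactants: 13 (2E,6E)-9-[(2R)-6-acetoxy-2,8-dimethylchroman-2-yl]-2,6-dimethylnona-2,6-dienal
Product: 14 (2E,6E)-9-[(2R)-6-acetoxy-2,8-dimethylchroman-2-yl]-2,6-dimethylnona-2,6-dienoic acid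
Conditions: NaClO2, NaH2PO4, 2-methyl-2-butene, t-BuOH/H2O, 0 °C to rt
Reagents that add atoms: sodium chlorite, [Na+].[O-]Cl=O
Why: Pinnick oxidation converts the α,β-unsaturated aldehyde to the acid without isomerising the double bond, and the alkene scavenger removes hypochlorous acid before it can attack the internal alkene or the arene.

Step 11
Reactants: 14 (2E,6E)-9-[(2R)-6-acetoxy-2,8-dimethylchroman-2-yl]-2,6-dimethylnona-2,6-dienoic acid
Product: 15 (2E,6E)-9-[(2R)-6-hydroxy-2,8-dimethylchroman-2-yl]-2,6-dimethylnona-2,6-dienoic acid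
Conditions: LiOH, degassed THF/H2O, Ar, rt; then 1 M HCl to pH 3
Reagents that add atoms: none
Why: Saponification of the aryl acetate is fast at room temperature, the quaternary ether stereocentre C2 cannot epimerise, and exclusion of air protects the chromanolate from oxidation.

**Compound list**

1 | 4-methoxy-2-methylphenol | COc1ccc(O)c(C)c1 | starting material
2 | 2-bromo-4-methoxy-6-methylphenol | COc1cc(C)c(O)c(Br)c1 | intermediate
3 | 1-bromo-2,5-dimethoxy-3-methylbenzene | COc1cc(C)c(OC)c(Br)c1 | intermediate
4 | (2E,6E)-farnesyl bromide, (2E,6E)-1-bromo-3,7,11-trimethyldodeca-2,6,10-triene | C/C(=C\CBr)CC/C=C(\C)CCC=C(C)C | starting material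
5 | (2,5-dimethoxy-3-methylphenyl)lithium | [Li]c1cc(OC)cc(C)c1OC | intermediate (not isolated)
6 | (2,5-dimethoxy-3-methylphenyl)copper | [Cu]c1cc(OC)cc(C)c1OC | intermediate (not isolated)
7 | 1-[(2E,6E)-3,7,11-trimethyldodeca-2,6,10-trien-1-yl]-2,5-dimethoxy-3-methylbenzene | COc1cc(C)c(OC)c(C/C=C(\C)CC/C=C(\C)CCC=C(C)C)c1 | intermediate
8 | 2-methyl-6-[(2E,6E)-3,7,11-trimethyldodeca-2,6,10-trien-1-yl]cyclohexa-2,5-diene-1,4-dione | CC1=CC(=O)C=C(C/C=C(\C)CC/C=C(\C)CCC=C(C)C)C1=O | intermediate
9 | 2-methyl-6-[(2E,6E)-3,7,11-trimethyldodeca-2,6,10-trien-1-yl]benzene-1,4-diol | Cc1cc(O)cc(C/C=C(\C)CC/C=C(\C)CCC=C(C)C)c1O | intermediate (key-step precursor)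
10 | (2R)-2-[(3E)-4,8-dimethylnona-3,7-dien-1-yl]-2,8-dimethylchroman-6-ol | C/C(=C\CC[C@]1(C)CCc2cc(O)cc(C)c2O1)CCC=C(C)C | intermediate (key-step product)
11 | (2R)-2-[(3E)-4,8-dimethylnona-3,7-dien-1-yl]-2,8-dimethylchroman-6-yl acetate | C/C(=C\CC[C@]1(C)CCc2cc(OC(C)=O)cc(C)c2O1)CCC=C(C)C | intermediate
12 | (2R)-2-[(3E,7E)-9-hydroxy-4,8-dimethylnona-3,7-dien-1-yl]-2,8-dimethylchroman-6-yl acetate | C/C(=C\CC[C@]1(C)CCc2cc(OC(C)=O)cc(C)c2O1)CC/C=C(\C)CO | intermediate
13 | (2E,6E)-9-[(2R)-6-acetoxy-2,8-dimethylchroman-2-yl]-2,6-dimethylnona-2,6-dienal | C/C(=C\CC[C@]1(C)CCc2cc(OC(C)=O)cc(C)c2O1)CC/C=C(\C)C=O | intermediate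
14 | (2E,6E)-9-[(2R)-6-acetoxy-2,8-dimethylchroman-2-yl]-2,6-dimethylnona-2,6-dienoic acid | C/C(=C\CC[C@]1(C)CCc2cc(OC(C)=O)cc(C)c2O1)CC/C=C(\C)C(=O)O | intermediate
15 | (2E,6E)-9-[(2R)-6-hydroxy-2,8-dimethylchroman-2-yl]-2,6-dimethylnona-2,6-dienoic acid | C/C(=C\CC[C@]1(C)CCc2cc(O)cc(C)c2O1)CC/C=C(\C)C(=O)O | target

**Step count and risks**

Total step count: 11. Longest linear sequence: 11 steps (1 to 15); farnesyl bromide 4 is bought and enters at step 3.

Steps most likely to fail:

1. Step 6 (enzymatic ring closure). The C15 chain is shorter than those of the enzyme's natural substrates, so binding in the lipophilic channel may be weak and turnover slow. The hydroquinone may also re-oxidise to the quinone before it is processed, leaving conversion low. Fallback from quinone 8, returning at chroman 10: heating 8 in pyridine should tautomerise it to the ortho-quinone methide, whose oxa-6π electrocyclisation gives racemic 2-[(3E)-4,8-dimethylnona-3,7-dien-1-yl]-2,8-dimethyl-2H-chromen-6-ol F1. Sodium in boiling ethanol should then reduce only the styrene-like C3=C4 bond, giving racemic 2-[(3E)-4,8-dimethylnona-3,7-dien-1-yl]-2,8-dimethylchroman-6-ol F2. Preparative HPLC on a cellulose tris(3,5-dimethylphenylcarbamate) phase would separate (R)-chromanol 10 from (2S)-2-[(3E)-4,8-dimethylnona-3,7-dien-1-yl]-2,8-dimethylchroman-6-ol F3. This gives up the enzymatic stereocontrol in exchange for known chemistry and a resolution.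

2. Step 8 (allylic oxidation). Oxidation may also occur at the allylic methylene or methyl of the internal alkene, may run on to the enal unevenly, or may stall. Fallback from acetate 11, returning at target 15: N-bromosuccinimide in THF/water at 0 °C should form the terminal bromohydrin (2R)-2-[(3E)-7-bromo-8-hydroxy-4,8-dimethylnon-3-en-1-yl]-2,8-dimethylchroman-6-yl acetate F4 (both C7' epimers). DBU in CH2Cl2 closes it to (2R)-2-[(3E)-6-(3,3-dimethyloxiran-2-yl)-4-methylhex-3-en-1-yl]-2,8-dimethylchroman-6-yl acetate F5. H5IO6 in THF/Et2O cleaves the epoxide to (2R)-2,8-dimethyl-2-[(3E)-4-methyl-7-oxohept-3-en-1-yl]chroman-6-yl acetate F6. Wittig reaction with ethyl 2-(triphenylphosphoranylidene)propanoate in CH2Cl2 should give, E-selectively, ethyl (2E,6E)-9-[(2R)-6-acetoxy-2,8-dimethylchroman-2-yl]-2,6-dimethylnona-2,6-dienoate F7. LiOH in degassed THF/H2O under argon then cleaves both esters to 15.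

3. Step 3 (allylation). The arylcopper may attack at C3 of the allyl unit (allylic transposition to the branched isomer), the 2E geometry may erode, or farnesyl bromide may homocouple. Fallback from bromide 3, returning at 7: bromine–lithium exchange (n-BuLi, THF, −78 °C) and quenching with Bu3SnCl gives tributyl(2,5-dimethoxy-3-methylphenyl)stannane F8. Stille coupling with 4 under zerovalent palladium catalysis (Pd2(dba)3, AsPh3, THF, 50 °C) should join the aryl group to the primary allyl terminus with retention of the E geometry, giving 7.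

**Further compounds**

F1 | step 6 | racemic 2-[(3E)-4,8-dimethylnona-3,7-dien-1-yl]-2,8-dimethyl-2H-chromen-6-ol | C/C(=C\CCC1(C)C=Cc2cc(O)cc(C)c2O1)CCC=C(C)C
F2 | step 6 | racemic 2-[(3E)-4,8-dimethylnona-3,7-dien-1-yl]-2,8-dimethylchroman-6-ol | C/C(=C\CCC1(C)CCc2cc(O)cc(C)c2O1)CCC=C(C)C
F3 | step 6 | (2S)-2-[(3E)-4,8-dimethylnona-3,7-dien-1-yl]-2,8-dimethylchroman-6-ol | C/C(=C\CC[C@@]1(C)CCc2cc(O)cc(C)c2O1)CCC=C(C)C
F4 | step 8 | (2R)-2-[(3E)-7-bromo-8-hydroxy-4,8-dimethylnon-3-en-1-yl]-2,8-dimethylchroman-6-yl acetate (C7' epimers) | C/C(=C\CC[C@]1(C)CCc2cc(OC(C)=O)cc(C)c2O1)CCC(Br)C(C)(C)O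
F5 | step 8 | (2R)-2-[(3E)-6-(3,3-dimethyloxiran-2-yl)-4-methylhex-3-en-1-yl]-2,8-dimethylchroman-6-yl acetate | C/C(=C\CC[C@]1(C)CCc2cc(OC(C)=O)cc(C)c2O1)CCC1OC1(C)C
F6 | step 8 | (2R)-2,8-dimethyl-2-[(3E)-4-methyl-7-oxohept-3-en-1-yl]chroman-6-yl acetate | C/C(=C\CC[C@]1(C)CCc2cc(OC(C)=O)cc(C)c2O1)CCC=O
F7 | step 8 | ethyl (2E,6E)-9-[(2R)-6-acetoxy-2,8-dimethylchroman-2-yl]-2,6-dimethylnona-2,6-dienoate | C/C(=C\CC[C@]1(C)CCc2cc(OC(C)=O)cc(C)c2O1)CC/C=C(\C)C(=O)OCC
F8 | step 3 | tributyl(2,5-dimethoxy-3-methylphenyl)stannane | CCCC[Sn](CCCC)(CCCC)c1cc(OC)cc(C)c1OC
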